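The alder and oak runs, read between 0.667 min and 1.33 min, gave a pseudo-first-order constant k, the rise in product per minute over the mean substrate standing: 2.94 min⁻¹ for alder and 3.08 min⁻¹ for oak.

| setting | alder | oak | elm | flask |
|---|---|---|---|---|
| substrate | 0.050 M (fed, over 1.5 min) | 0.050 M (fed, over 1.5 min) | 0.075 M (fed, over 1.5 min) | 0.050 M (fed, over 1.5 min) |
| acid | 0.034 mM | 0.075 mM | 0.050 mM | 0.0500 mM |
| remark | run made earlier; the fed solution adds 0.10 times the starting volume | run made earlier; the fed solution adds 0.10 times the starting volume | run made earlier; the fed solution adds 0.10 times the starting volume | the fed solution adds 0.10 times the starting volume |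
| time |  |  |  | 2.5 min |

| run | time / min | substrate / % | product / % |
|---|---|---|---|
| alder | 0.200 | 13.5 | 0 |
| alder | 0.667 | 31.9 | 11.5 |
| alder | 1.33 | 23.5 | 65.5 |
| alder | 2.00 | 1.9 | 97.8 |
| alder | 2.50 | 0 | 99.8 |
| oak | 0.200 | 12.8 | 0.8 |
| oak | 0.417 | 23.7 | 3.8 |
| oak | 0.667 | 29.6 | 15.3 |
| oak | 1.33 | 21.6 | 67.6 |
| oak | 2.50 | 0.6 | 99.9 |
| elm | 0.200 | 13.5 | 1.2 |
| elm | 0.417 | 23.5 | 5.3 |
| elm | 0.667 | 27.8 | 15.7 |
| elm | 1.33 | 16.2 | 71.6 |
| elm | 2.50 | 1.1 | 100.9 |

(each reading ± 0.5 percentage points)

- part of the substrate that has reacted at 2.5 min
- pH of the solution at 2.5 min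

- acid is the free proton; pH is minus the decimal logarithm of its molar concentration
- amounts are per litre of the starting volume; all of the dose is in the solution fed
- the earlier runs were read with a standard deviation of 0.5 percentage points
- percentages count the whole charge, also what has not yet gone in

The new flask's acid lies between those two runs, so I took their mean, 3.01 min⁻¹, and folded it with the dosing time:

Da = k × dosing time = 4.52

This Damköhler number counts the substrate lifetimes that fit into the dosing time. While feed and loss balance, the share of the charge standing is its inverse. After the feed, that share falls by a factor e every dosing time over Da.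

share at end of feed = 1/Da = 22.1%

I tested this on alder. For 2.00 min it gave 4.91%, but alder read 1.9%, which is less. So one number was not enough. That reading implied a late constant of 4.91 min⁻¹, larger than k.

decades lost after the feed = 2.13

substrate left = 0.163%

So I expected 99.8% reacted in the flask. My number gave no pH.

The forecast, holding that “the reaction is self-accelerating”, gave 99.8% (99.3% to 100%) and pH 3.4 (3.15 to 3.7).

The flask gave 99.8% reacted, inside its range, and pH 3.06, lower than the range's low end of 3.15, though within the tolerance.

    substrate + acid → weak acid + acid + product (k = 89.0 L mol⁻¹ s⁻¹)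
    weak acid ⇌ conjugate base + acid, settled at all times (K = 1.60 × 10⁻⁵ M)
    substrate → weak acid + product (k = 1.60 × 10⁻⁵ s⁻¹)

The flask held 0.21% substrate at 2.50 min, against my 0.163%. With all else held, the answer moved by 5 points at a substrate charge of 0.0129 M. The neighbour was the same flask read at 1.5 min, the end of the feed. There 1/Da gave 22.1% standing, and the neighbour held less, 19.5% substrate, with 80.5% reacted.

The runs are calculated with made-up constants, and the scatter is random.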